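**Assumption (one line):** germacrane numbering is used throughout (ring C1–C10; C11–C13 = the lactone three-carbon unit; C14 = ester carbon on C10; C15 = methyl on C4), and the ligand antipode in step 2 is taken to be the one that gives Re-face addition to prenal.

## Retrosynthetic overview

1. γ-Lactone (second ring, formed last): allylic oxidation of the C12 methyl of a 7-isopropenyl group and oxidative lactonization onto 6-OH, the germacrene A → acid → 6,12-olide logic.
2. Ten-membered ring (first ring): C6–C7 bond by a cyclase-like head-to-tail closure, a Lewis-acid carbonyl-ene reaction of acyclic aldehyde 10 (C6 aldehyde as electrophile, distal isopropylidene as nucleophile, loss of a C13 proton); it sets C6 and C7.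
3. Acyclic 2,3-dihydrofarnesal-type chain 10: E-selective cross-metathesis (C1=C10) of (S)-3-methylhept-6-enal (from (S)-citronellal, which supplies C4) with the 2-substituted acrylate 9.
4. Acrylate 9: catalytic asymmetric 2-(methoxycarbonyl)allylation of prenal (sets C8), then angeloylation.

## Route

**Step 1**
Reactants: 1 (S)-citronellal
Product: 2 (3S)-3-methylhept-6-enal
Conditions: [RuCl2(H2IMes)(=CH-C6H4-2-OiPr)] (second-generation Hoveyda–Grubbs catalyst, 2 mol%), ethylene (10 bar), toluene, 60 °C
Reagents that add atoms: ethylene C=C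
Why: Ethenolysis (olefin cross-metathesis with ethylene) cuts the prenyl terminus to a vinyl group, driven by ethylene pressure and loss of volatile isobutene; the aldehyde is tolerated and the chiral-pool centre (future C4, S) is untouched.

**Step 2**
Reactants: 3 3-methylbut-2-enal (prenal); 4 methyl 2-(bromomethyl)acrylate
Product: 6 methyl (4R)-4-hydroxy-6-methyl-2-methylenehept-5-enoate, via TMS ether 5 (not isolated)
Conditions: CrCl2 (10 mol%), Nakada-type chiral 1,8-bis(oxazolinyl)carbazole ligand (12 mol%), Mn powder, Me3SiCl, iPr2NEt (0.3 equiv), THF, 0 °C → rt; then citric acid, MeOH, 0 °C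
Reagents that add atoms: none
Why: Catalytic asymmetric Nozaki–Hiyama–Kishi 2-(alkoxycarbonyl)allylation, in which the allyl–chromium species (trivalent chromium) adds 1,2 to the enal through a ligand-controlled chair transition state on the Re face and sets C8 as R, with Mn turning the chromium over, Me3SiCl releasing the alkoxide, and a cold weak-acid desilylation that leaves the γ-hydroxy ester unlactonized.

**Step 3**
Reactants: 6 methyl (4R)-4-hydroxy-6-methyl-2-methylenehept-5-enoate; 7 angelic acid
Product: 9 methyl (4R)-4-(angeloyloxy)-6-methyl-2-methylenehept-5-enoate, via mixed anhydride 8 (not isolated)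
Conditions: 7, 2,4,6-Cl3C6H2COCl, Et3N, toluene, rt, 2 h; then 6, 60 °C
Reagents that add atoms: none
Why: Yamaguchi esterification run without DMAP, where the alcohol attacks the unhindered angeloyl carbonyl of the mixed anhydride, so no nucleophilic catalyst is present to isomerize the Z-enoate to tiglate and C8 is acylated with retention.

**Step 4**
Reactants: 2 (3S)-3-methylhept-6-enal (3 equiv); 9 methyl (4R)-4-(angeloyloxy)-6-methyl-2-methylenehept-5-enoate
Product: 10 methyl (2E,6S)-2-[(2R)-2-(angeloyloxy)-4-methylpent-3-en-1-yl]-6-methyl-8-oxooct-2-enoate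
Conditions: [RuCl2(H2IMes)(=CH-C6H4-2-OiPr)] (10 mol%), 1,4-benzoquinone (20 mol%), CH2Cl2, 40 °C, argon sparge
Reagents that add atoms: none
Why: Olefin cross-metathesis of a terminal alkene with a 1,1-disubstituted acrylate gives the thermodynamic E-trisubstituted enoate (C2 cis to C9, the ring-cis geometry needed later), while the hindered allylic-oxygenated isopropylidene and the angelate are slow spectator olefins and the aldehyde is tolerated.

**Step 5**
Reactants: 10 methyl (2E,6S)-2-[(2R)-2-(angeloyloxy)-4-methylpent-3-en-1-yl]-6-methyl-8-oxooct-2-enoate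
Product: 11 methyl (4S,6R,7S,8R)-8-angeloyloxy-6-hydroxygermacra-1(10)E,11(13)-dien-14-oate (ten-membered ring C1–C10; C1=C10 ring-cis with CO2Me on C10; CH3 on C4; OH on C6; isopropenyl on C7; angelate on C8)
Conditions: preformed MeAl(OAr)2 (Ar = 4-bromo-2,6-di-tert-butylphenyl, 3 equiv), CH2Cl2, −78 → −40 °C, syringe-pump addition of 10 (final 1 mM); aq. KNaC4H4O6
Reagents that add atoms: none
Why: Proposed new method: a macrocyclic Lewis-acid carbonyl-ene (Prins-type) closure that copies the germacrene cyclase — the bulky aldehyde-selective aluminium aryloxide activates only C6=O as the electrophile, the isopropylidene is the sole π-nucleophile (both enoates are electron-poor, and the E-enoate already holds C2 and C9 cis so the chain is pre-folded), C7 attacks C6 and the developing C11 cation is quenched by concerted C13–H transfer to oxygen in a chair-like six-centre transition state that puts H6 anti to H7 (the closest known reaction is the aluminium-promoted citronellal → isopulegol ene cyclization, and Lewis-acid macro-ene closures to 14-membered cembranoid rings are the nearest ring-size precedent), while C8 steers the C7 face through the allylic-strain-minimized conformer (H8 eclipsing the alkene, tether carbon C9 anti to the forming bond, angelate outside), giving 6R,7S.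

**Step 6**
Reactants: 11 methyl (4S,6R,7S,8R)-8-angeloyloxy-6-hydroxygermacra-1(10)E,11(13)-dien-14-oate
Product: 12 methyl (4S,6R,7S,8R)-8-angeloyloxy-6,12-dihydroxygermacra-1(10)E,11(13)-dien-14-oate
Conditions: SeO2 (0.3 equiv), t-BuOOH (3 equiv), salicylic acid (0.1 equiv), CH2Cl2, 0 °C → rt
Reagents that add atoms: tert-butyl hydroperoxide CC(C)(C)OO (terminal oxidant; its oxygen is delivered through catalytic SeO2)
Why: SeO2 allylic oxidation (ene reaction then [2,3]-sigmatropic shift) hydroxylates the methyl of the 1,1-disubstituted isopropenyl group (CH3 preferred over the hindered C7–H) and leaves the alkene in place, while the allylic positions of the two enoates are deactivated; no stereocentre is touched.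

**Step 7**
Reactants: 12 methyl (4S,6R,7S,8R)-8-angeloyloxy-6,12-dihydroxygermacra-1(10)E,11(13)-dien-14-oate
Product: 15 CNP0510087.1 (target), via hydroxy enal 13 (not isolated), via lactol 14 (not isolated)
Conditions: TEMPO (0.2 equiv), PhI(OAc)2 (3 equiv), CH2Cl2, rt
Reagents that add atoms: none
Why: TEMPO/PhI(OAc)2 oxidative lactonization, in which the primary allylic alcohol is oxidized selectively to the enal, the 6-OH closes the five-membered lactol and a second oxidation gives the α-methylene-γ-lactone, trans-fused because C6 and C7 are already fixed.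

## Compound list

1 | (S)-citronellal, (3S)-3,7-dimethyloct-6-enal | O=CC[C@@H](C)CCC=C(C)C | starting material
2 | (3S)-3-methylhept-6-enal | O=CC[C@@H](C)CCC=C | intermediate
3 | 3-methylbut-2-enal (prenal) | CC(C)=CC=O | starting material
4 | methyl 2-(bromomethyl)acrylate | C=C(CBr)C(=O)OC | starting material
5 | methyl (4R)-6-methyl-2-methylene-4-(trimethylsilyloxy)hept-5-enoate | C=C(C(=O)OC)C[C@@H](O[Si](C)(C)C)C=C(C)C | intermediate (not isolated)
6 | methyl (4R)-4-hydroxy-6-methyl-2-methylenehept-5-enoate | C=C(C(=O)OC)C[C@@H](O)C=C(C)C | intermediate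
7 | angelic acid, (Z)-2-methylbut-2-enoic acid | C/C=C(/C)C(=O)O | starting material
8 | angelic 2,4,6-trichlorobenzoic anhydride | C/C=C(/C)C(=O)OC(=O)c1c(Cl)cc(Cl)cc1Cl | intermediate (not isolated)
9 | methyl (4R)-4-(angeloyloxy)-6-methyl-2-methylenehept-5-enoate | C=C(C(=O)OC)C[C@@H](OC(=O)/C(C)=C\C)C=C(C)C | intermediate
10 | methyl (2E,6S)-2-[(2R)-2-(angeloyloxy)-4-methylpent-3-en-1-yl]-6-methyl-8-oxooct-2-enoate | O=CC[C@@H](C)CC/C=C(/C(=O)OC)C[C@@H](OC(=O)/C(C)=C\C)C=C(C)C | intermediate
11 | methyl (4S,6R,7S,8R)-8-angeloyloxy-6-hydroxygermacra-1(10)E,11(13)-dien-14-oate | O[C@@H]1C[C@@H](C)CC/C=C(/C(=O)OC)C[C@@H](OC(=O)/C(C)=C\C)[C@H]1C(C)=C | intermediate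
12 | methyl (4S,6R,7S,8R)-8-angeloyloxy-6,12-dihydroxygermacra-1(10)E,11(13)-dien-14-oate | O[C@@H]1C[C@@H](C)CC/C=C(/C(=O)OC)C[C@@H](OC(=O)/C(C)=C\C)[C@H]1C(=C)CO | intermediate
13 | methyl (4S,6R,7S,8R)-8-angeloyloxy-6-hydroxy-12-oxogermacra-1(10)E,11(13)-dien-14-oate | O[C@@H]1C[C@@H](C)CC/C=C(/C(=O)OC)C[C@@H](OC(=O)/C(C)=C\C)[C@H]1C(=C)C=O | intermediate (not isolated)
14 | 6,12-lactol of 13 (cyclic hemiacetal, anomeric mixture) | C=C1C(O)O[C@@H]2C[C@@H](C)CC/C=C(/C(=O)OC)C[C@@H](OC(=O)/C(C)=C\C)[C@@H]12 | intermediate (not isolated)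
15 | CNP0510087.1, methyl (4S,6R,7S,8R)-8-angeloyloxy-12-oxo-6,12-epoxygermacra-1(10)E,11(13)-dien-14-oate | C=C1C(=O)O[C@@H]2C[C@@H](C)CC/C=C(/C(=O)OC)C[C@@H](OC(=O)/C(C)=C\C)[C@@H]12 | target

## Totals and risks

Total step count: 7. Longest linear sequence: 6 steps (3 + 4 → 6 → 9 → 10 → 11 → 12 → 15).

**Step 5 (macrocyclic carbonyl-ene).** This is the step most likely to fail. A ten-membered ring is the hardest size to close, the allylic angelate can ionize under Lewis acid, and the C7 face selectivity relative to C8 rests on a model. Fallback, from 10 and returning at 11: replace the ene closure by an intramolecular Nozaki–Hiyama–Kishi allylation. SeO2/t-BuOOH oxidizes the E-methyl of the isopropylidene of 10 (the only electron-rich alkene) to the (E)-allylic alcohol F1. CBr4/PPh3 converts it to the allylic bromide F2. CrCl2 in THF/DMF at high dilution then generates an allylchromium species (trivalent chromium) that adds through C7 to the C6 aldehyde in a closed chair transition state (anti adduct), giving the same 6-hydroxy-7-isopropenyl macrocycle 11.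

**Step 4 (cross-metathesis).** The 2-substituted acrylate is a sluggish partner and the isopropylidene of 9 can be attacked by the ruthenium methylidene. Fallback, from 1 and 7 and returning at 10: build C1=C10 by Wittig olefination instead of metathesis. Acetalization of 1 (HC(OMe)3, MeOH, cat. TsOH) gives (S)-citronellal dimethyl acetal F3. Ozonolysis (O3, CH2Cl2/MeOH, −78 °C; Me2S) gives (S)-6,6-dimethoxy-4-methylhexanal F4. Wittig reaction with commercial (triphenylphosphoranylidene)succinic anhydride (CH2Cl2, rt) gives the (E)-alkylidenesuccinic anhydride F5. (CH3)2C=CHMgBr with catalytic CuI at −78 °C opens the non-conjugated carbonyl to the keto acid F6. Me3SiCHN2 in MeOH/toluene gives the keto ester F7. Reduction with (S)-2-methyl-CBS-oxazaborolidine and catecholborane at −78 °C gives the (R)-allylic alcohol F8. Yamaguchi angeloylation with 7 as in step 3 gives the angelate acetal F9, and aqueous acetic acid frees the aldehyde to give 10.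

**Step 6 (SeO2 allylic oxidation).** Conversion may be low, or the C7–H, the 6-OH or the angelate may react on this crowded substrate. Fallback, from 11 and returning at 14: install the C12 oxygen through an allylic chloride. Ca(OCl)2 with solid CO2 in CH2Cl2/H2O at 0 °C effects an ene-type electrophilic chlorination of the isopropenyl group to the 12-chloride F10. N-methylmorpholine N-oxide with catalytic NaI in MeCN oxidizes the chloride to the enal, which closes onto 6-OH as lactol 14. This is taken on with the TEMPO/PhI(OAc)2 conditions of step 7.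

## Further compounds

F1 | step 5 | methyl (2E,6S)-2-[(2R,3E)-2-(angeloyloxy)-5-hydroxy-4-methylpent-3-en-1-yl]-6-methyl-8-oxooct-2-enoate | O=CC[C@@H](C)CC/C=C(/C(=O)OC)C[C@@H](OC(=O)/C(C)=C\C)/C=C(\C)CO
F2 | step 5 | methyl (2E,6S)-2-[(2R,3E)-2-(angeloyloxy)-5-bromo-4-methylpent-3-en-1-yl]-6-methyl-8-oxooct-2-enoate | O=CC[C@@H](C)CC/C=C(/C(=O)OC)C[C@@H](OC(=O)/C(C)=C\C)/C=C(\C)CBr
F3 | step 4 | (S)-citronellal dimethyl acetal, (6S)-8,8-dimethoxy-2,6-dimethyloct-2-ene | COC(OC)C[C@@H](C)CCC=C(C)C
F4 | step 4 | (4S)-6,6-dimethoxy-4-methylhexanal | COC(OC)C[C@@H](C)CCC=O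
F5 | step 4 | (E)-3-[(4S)-6,6-dimethoxy-4-methylhexylidene]dihydrofuran-2,5-dione | COC(OC)C[C@@H](C)CC/C=C1\CC(=O)OC1=O
F6 | step 4 | (2E)-2-[(4S)-6,6-dimethoxy-4-methylhexylidene]-6-methyl-4-oxohept-5-enoic acid | COC(OC)C[C@@H](C)CC/C=C(/C(=O)O)CC(=O)C=C(C)C
F7 | step 4 | methyl (2E)-2-[(4S)-6,6-dimethoxy-4-methylhexylidene]-6-methyl-4-oxohept-5-enoate | COC(OC)C[C@@H](C)CC/C=C(/C(=O)OC)CC(=O)C=C(C)C
F8 | step 4 | methyl (2E,4R)-2-[(4S)-6,6-dimethoxy-4-methylhexylidene]-4-hydroxy-6-methylhept-5-enoate | COC(OC)C[C@@H](C)CC/C=C(/C(=O)OC)C[C@@H](O)C=C(C)C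
F9 | step 4 | methyl (2E,4R)-4-(angeloyloxy)-2-[(4S)-6,6-dimethoxy-4-methylhexylidene]-6-methylhept-5-enoate | COC(OC)C[C@@H](C)CC/C=C(/C(=O)OC)C[C@@H](OC(=O)/C(C)=C\C)C=C(C)C
F10 | step 6 | methyl (4S,6R,7S,8R)-8-angeloyloxy-12-chloro-6-hydroxygermacra-1(10)E,11(13)-dien-14-oate | O[C@@H]1C[C@@H](C)CC/C=C(/C(=O)OC)C[C@@H](OC(=O)/C(C)=C\C)[C@H]1C(=C)CCl
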